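The numbers in the tables were computed from invented constants; noise was put on by code.

No constants are given, so read what you need off the two earlier runs.

common to all: reagent 0.105 M

| charge | substrate | remark | time |
|---|---|---|---|
| Saturday's | 0.050 M | run made earlier |  |
| Thursday's | 0.075 M | run made earlier |  |
| flask | 0.10 M |  | 25 min |

- Saturday's (time / min: substrate / %, first product / %): 2.50: 80.0, 2.8; 8.00: 67.3, 10.4; 12.0: 59.1, 13.6; 20.0: 53.8, 15.4
- Thursday's (time / min: substrate / %, first product / %): 5.00: 71.9, 7.7; 10.0: 63.0, 11.9; 15.0: 57.6, 13.5; 20.0: 55.4, 16.3

(each reading ± 1 percentage point)

- substrate at 25 min, in percent of the substrate charged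
- first product at 25 min, in percent of the substrate charged
- double product at 25 min, in percent of the substrate charged



Start with the bench rule: with reagent in excess, treat the loss of substrate as pseudo-first-order, so percent curves ignore the charge. Saturday's and Thursday's runs show 53.8 % and 55.4 % of substrate at 20.0 min. Find the border with c(substrate)/c(reagent): 0.476 on Saturday, 0.952 in the new flask. In the new flask the same percent of substrate costs twice the share of reagent that it costs on Saturday, so correct for it.

Now look at the balance. On Saturday it is short by 17.2 % at 2.50 min and by 22.3 % at 8.00 min. Treat this early loss as a fast step at balance, and define the parking ratio as the missing share over the substrate still present at that second reading: 0.331, a reading with its scatter.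

Reckon with the pool, substrate times one plus that ratio. Saturday's pool falls to 71.6 % at 20.0 min, which gives 0.0167 min⁻¹. Scale this by the mean reagent left, 93.2 % on Saturday and 83.8 % in the new flask. The flask's pool at 25 min is then 68.7 %, so I expect 51.6 % of substrate. Hold first product at the mean of the last readings, 15.8 %. That leaves 15.4 % for double product and any unseen product.

The forecast gave 55 %, 16.5 % and 28.5 %, holding that “there is a fast early route”; its double product stands above my remainder.

The flask gives 52.1 % substrate, 16.5 % first product and 2.14 % double product.

    substrate ⇌ dormant form (K = 0.320, k = 0.130 min⁻¹)
    substrate + reagent → first product + by-product (k = 0.220 L mol⁻¹ min⁻¹)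
    first product ⇌ isomer of the product (K = 8.60, k = 0.0430 min⁻¹)
    reagent + first product → double product + by-product (k = 0.0870 L mol⁻¹ min⁻¹)

At 9.84 min this flask sends first product into isomer of the product 5.6 times as fast as into double product, counting the forward rate of the reversible step. At 25.0 min it holds 12.1 % of isomer of the product beside 2.14 % of double product. The step to the dormant form has a relaxation half-life of 1.29 min, short against 25 min. The ratio of dormant form to substrate in this flask at 25.0 min is 0.330, beside the parking ratio of 0.331. Read at 40.0 min, the same flask holds 44.3 % of substrate; the parking ratio puts the dormant form at 14.7 %, and it stands at 14.5 %.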